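## Retrosynthetic overview

Atom labels C1–C9 follow the bicyclo[3.3.1]nonane numbering of the target (C1 prenyl bridgehead, C3 acyl, C5 methyl bridgehead, C7 CH‑prenyl, C8 CMe2, C9 bridging C=O).

1. C7 endo‑prenyl ⇐ exo‑face hydroboration and B‑alkyl Suzuki coupling of a C7 exocyclic methylene (15).
2. Key disconnection C1–C8 (vicinal quaternary carbons): C1 of a dearomatised acylphloroglucinol is made electrophilic as an iodine(III) enolonium and is attacked by the γ‑carbon of a tethered allylsilane; this closes ring 2 (C1–C8–C7–C6–C5–C9).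
3. C5–C6 ⇐ Pd‑catalysed asymmetric dearomative allylation of arene 5 with allylic carbonate 12; this sets C5, which later dictates C1.
4. 5 ⇐ 2‑methylphloroglucinol (acylation, C‑prenylation); 12 ⇐ but‑2‑yn‑1‑ol in one pot (carbomagnesiation, methylation, O‑acylation).
5. Ring order: ring 1 (C1–C2–C3–C4–C5–C9) is the purchased arene; ring 2 is formed in the key step.

Assumption: compounds are drawn as single enol tautomers (target as the 4‑hydroxy‑2,9‑dione), and the (R,R)‑ligand in step 4 is taken to give (6R)‑13; if induction is opposite, the (S,S)‑ligand is used.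

## Route

Step 1
Reactants: 1 2-methylbenzene-1,3,5-triol (2-methylphloroglucinol); 2 2-methylpropanoyl chloride
Product: 3 2-methyl-1-(2,4,6-trihydroxy-3-methylphenyl)propan-1-one
Conditions: AlCl3 (3.5 equiv), PhNO2–CH2Cl2, 0 → 60 °C; aq HCl work-up
Reagents that add atoms: 2-methylpropanoyl chloride 2, CC(C)C(=O)Cl
Why: Friedel–Crafts C‑acylation of the electron‑rich triol at one of its two equivalent free ring carbons; no stereocentre is formed.

Step 2
Reactants: 3 2-methyl-1-(2,4,6-trihydroxy-3-methylphenyl)propan-1-one; 4 1-bromo-3-methylbut-2-ene (prenyl bromide)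
Product: 5 2-methyl-1-[2,4,6-trihydroxy-3-methyl-5-(3-methylbut-2-en-1-yl)phenyl]propan-1-one
Conditions: 4 (1.0 equiv), 10% aq KOH, 0 °C; then acidify
Reagents that add atoms: 1-bromo-3-methylbut-2-ene 4, CC(C)=CCBr
Why: C‑alkylation of the phenoxide in water (standard C‑prenylation of acylphloroglucinols) at the only free ring carbon; no stereocentre is formed.

Step 3
Reactants: 6 but-2-yn-1-ol; 7 (trimethylsilyl)methylmagnesium chloride; 8 iodomethane; 9 methyl carbonochloridate (methyl chloroformate)
Product: 12 methyl 3-methyl-2-[(trimethylsilyl)methyl]but-2-en-1-yl carbonate, via magnesacycle 10 (not isolated), via iodomagnesium alkoxide 11 (not isolated)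
Conditions: 7 (2.5 equiv), CuI (10 mol %), THF, reflux; then 8 (4 equiv), DMPU, 0 °C → rt; then 9 (3 equiv), 0 °C → rt
Reagents that add atoms: (trimethylsilyl)methylmagnesium chloride 7, C[Si](C)(C)C[Mg]Cl; iodomethane 8, CI; methyl carbonochloridate 9, COC(=O)Cl
Why: Copper‑catalysed anti‑carbomagnesiation of the propargylic alkoxide puts Me3SiCH2 on C2 and Mg on C3 (five‑membered chelate), copper‑mediated methylation of the alkenyl–Mg bond gives the isopropylidene terminus (alkene geometry becomes irrelevant), and the alkoxide is acylated in the same pot; no stereocentre is formed.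

Step 4
Reactants: 5 2-methyl-1-[2,4,6-trihydroxy-3-methyl-5-(3-methylbut-2-en-1-yl)phenyl]propan-1-one; 12 methyl 3-methyl-2-[(trimethylsilyl)methyl]but-2-en-1-yl carbonate
Product: 13 (6R)-3,5-dihydroxy-6-methyl-2-(3-methylbut-2-en-1-yl)-6-{3-methyl-2-[(trimethylsilyl)methyl]but-2-en-1-yl}-4-(2-methylpropanoyl)cyclohexa-2,4-dien-1-one
Conditions: Pd2(dba)3·CHCl3 (2.5 mol %), (R,R)-DACH-phenyl Trost ligand (7.5 mol %), 12 (1.05 equiv), THF, 0 °C → rt, argon
Reagents that add atoms: none
Why: Tsuji–Trost asymmetric allylic dearomatisation, in which the phenoxide (formed by the methoxide leaving group) attacks the CH2 terminus of the π‑allyl–Pd cation through its less hindered methyl‑bearing ring carbon faster than the silyl group is lost, and the chiral ligand pocket selects the enantiotopic face of the planar nucleophile to set the quaternary stereocentre (6R, the future C5).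

Step 5
Reactants: 13 (6R)-3,5-dihydroxy-6-methyl-2-(3-methylbut-2-en-1-yl)-6-{3-methyl-2-[(trimethylsilyl)methyl]but-2-en-1-yl}-4-(2-methylpropanoyl)cyclohexa-2,4-dien-1-one
Product: 15 (1R,5R)-4-hydroxy-5,8,8-trimethyl-7-methylidene-1-(3-methylbut-2-en-1-yl)-3-(2-methylpropanoyl)bicyclo[3.3.1]non-3-ene-2,9-dione, via iodine(III) enol ether 14 (not isolated)
Conditions: PhI(OAc)2 (1.1 equiv), (CF3)2CHOH–CH2Cl2 (1:4), −40 → 0 °C, argon; evaporate, chromatography
Reagents that add atoms: none
Why: Proposed new method: PhI(OAc)2 exchanges onto the free enol oxygen next to the prenyl‑bearing carbon C1 (the carbon at which such dearomatised acylphloroglucinols are oxidised; the C3 enol is chelated and carries three acyl groups), giving an O‑iodanyl enol ether that is an enolonium equivalent electrophilic at C1; the γ‑carbon (C8) of the tethered allylsilane attacks C1 in SN2′ fashion through a six‑membered transition state with loss of PhI, and the β‑silyl cation at C7 then loses Me3Si+ to leave the exocyclic methylene, so two normally nucleophilic carbons are joined as vicinal quaternary centres; C1 can only bond on the face that carries the C5 tether, so C5 fixes C1 (1R,5R); the closest known reaction types are the hypervalent‑iodine oxidative Hosomi–Sakurai allylation of phenols ("aromatic ring umpolung") and the α‑allylation of iodine(III) enolonium species and of oxidised 1,3‑dicarbonyls with allylsilanes.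

Step 6
Reactants: 15 (1R,5R)-4-hydroxy-5,8,8-trimethyl-7-methylidene-1-(3-methylbut-2-en-1-yl)-3-(2-methylpropanoyl)bicyclo[3.3.1]non-3-ene-2,9-dione; 16 9-borabicyclo[3.3.1]nonane (9-BBN); 17 1-bromo-2-methylprop-1-ene
Product: 19 (1R,5R,7R)-4-hydroxy-5,8,8-trimethyl-1,7-bis(3-methylbut-2-en-1-yl)-3-(2-methylpropanoyl)bicyclo[3.3.1]non-3-ene-2,9-dione, via bis(9-BBN) adduct 18 (not isolated)
Conditions: 16 (2.3 equiv, 0.5 M in THF), 0 → 40 °C; then 17 (3 equiv), Pd(dppf)Cl2 (8 mol %), AsPh3 (8 mol %), 3 M aq K3PO4, DMF, rt → 50 °C; dilute citric acid work-up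
Reagents that add atoms: 1-bromo-2-methylprop-1-ene 17, CC(C)=CBr
Why: Anti‑Markovnikov hydroboration of the 1,1‑disubstituted exocyclic alkene (9‑BBN leaves the trisubstituted prenyl alkene alone; one equivalent is taken up by the enol O–H) occurs from the open exo face because the endo face of C7 is blocked by the C2–C3–C4 bridge, so H is delivered exo and the CH2B arm ends endo (7R), and B‑alkyl Suzuki–Miyaura coupling with the alkenyl bromide converts that arm into the endo prenyl group.

## Compound list

1 | 2-methylbenzene-1,3,5-triol (2-methylphloroglucinol) | Cc1c(O)cc(O)cc1O | starting material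
2 | 2-methylpropanoyl chloride (isobutyryl chloride) | CC(C)C(=O)Cl | starting material
3 | 2-methyl-1-(2,4,6-trihydroxy-3-methylphenyl)propan-1-one | CC(C)C(=O)c1c(O)cc(O)c(C)c1O | intermediate
4 | 1-bromo-3-methylbut-2-ene (prenyl bromide) | CC(C)=CCBr | starting material
5 | 2-methyl-1-[2,4,6-trihydroxy-3-methyl-5-(3-methylbut-2-en-1-yl)phenyl]propan-1-one | CC(C)C(=O)c1c(O)c(C)c(O)c(CC=C(C)C)c1O | intermediate
6 | but-2-yn-1-ol | CC#CCO | starting material
7 | (trimethylsilyl)methylmagnesium chloride | C[Si](C)(C)C[Mg]Cl | starting material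
8 | iodomethane | CI | starting material
9 | methyl carbonochloridate (methyl chloroformate) | COC(=O)Cl | starting material
10 | 3-methyl-4-[(trimethylsilyl)methyl]-2,5-dihydro-1,2-oxamagnesole (cyclic alkenylmagnesium alkoxide) | CC1=C(C[Si](C)(C)C)CO[Mg]1 | intermediate
11 | iodomagnesium 3-methyl-2-[(trimethylsilyl)methyl]but-2-en-1-olate | CC(C)=C(CO[Mg]I)C[Si](C)(C)C | intermediate
12 | methyl 3-methyl-2-[(trimethylsilyl)methyl]but-2-en-1-yl carbonate | COC(=O)OCC(C[Si](C)(C)C)=C(C)C | intermediate
13 | (6R)-3,5-dihydroxy-6-methyl-2-(3-methylbut-2-en-1-yl)-6-{3-methyl-2-[(trimethylsilyl)methyl]but-2-en-1-yl}-4-(2-methylpropanoyl)cyclohexa-2,4-dien-1-one | CC(C)=C(C[Si](C)(C)C)C[C@@]1(C)C(=O)C(CC=C(C)C)=C(O)C(C(=O)C(C)C)=C1O | intermediate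
14 | (6R)-3-{[(acetyloxy)(phenyl)-λ3-iodanyl]oxy}-5-hydroxy-6-methyl-2-(3-methylbut-2-en-1-yl)-6-{3-methyl-2-[(trimethylsilyl)methyl]but-2-en-1-yl}-4-(2-methylpropanoyl)cyclohexa-2,4-dien-1-one | CC(C)=C(C[Si](C)(C)C)C[C@@]1(C)C(=O)C(CC=C(C)C)=C(OI(OC(C)=O)c2ccccc2)C(C(=O)C(C)C)=C1O | intermediate
15 | (1R,5R)-4-hydroxy-5,8,8-trimethyl-7-methylidene-1-(3-methylbut-2-en-1-yl)-3-(2-methylpropanoyl)bicyclo[3.3.1]non-3-ene-2,9-dione | C=C1C[C@@]2(C)C(=O)[C@](CC=C(C)C)(C(=O)C(C(=O)C(C)C)=C2O)C1(C)C | intermediate
16 | 9-borabicyclo[3.3.1]nonane (9-BBN, drawn as monomer) | B1C2CCCC1CCC2 | starting material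
17 | 1-bromo-2-methylprop-1-ene | CC(C)=CBr | starting material
18 | (1R,5R,7R)-7-[(9-borabicyclo[3.3.1]nonan-9-yl)methyl]-4-[(9-borabicyclo[3.3.1]nonan-9-yl)oxy]-5,8,8-trimethyl-1-(3-methylbut-2-en-1-yl)-3-(2-methylpropanoyl)bicyclo[3.3.1]non-3-ene-2,9-dione | C1CC2CCCC(C1)B2C[C@@H]1C[C@@]2(C)C(=O)[C@](CC=C(C)C)(C(=O)C(C(=O)C(C)C)=C2OB2C3CCCC2CCC3)C1(C)C | intermediate
19 | (1R,5R,7R)-4-hydroxy-5,8,8-trimethyl-1,7-bis(3-methylbut-2-en-1-yl)-3-(2-methylpropanoyl)bicyclo[3.3.1]non-3-ene-2,9-dione | CC(C)=CC[C@@H]1C[C@@]2(C)C(=O)[C@](CC=C(C)C)(C(=O)C(C(=O)C(C)C)=C2O)C1(C)C | target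

## Step count and risks

Total step count: 6. Longest linear sequence: 5 (steps 1, 2, 4, 5, 6; the carbonate branch is step 3).

**Step 5 (key ring closure).** Acetoxylation at C1, a radical 5‑exo closure to a bicyclo[3.2.1]octane, attack at C3, or protodesilylation may outrun the closure between two fully substituted carbons. The fallback abandons the two‑electron iodine(III) pathway for a one‑electron oxidative radical–polar crossover cyclisation. It sets out from 13: Mn(OAc)3·2H2O (2.2 equiv) with catalytic Cu(OAc)2 in AcOH at rt gives the C1‑centred electrophilic triketone radical, which adds 6‑endo to C8. The tertiary β‑silyl radical at C7 is oxidised by Cu(II) and loses the silyl group, so the route is rejoined directly at 15. New compounds: none F0.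

**Step 4 (asymmetric dearomative allylation).** The ee on this flat, trisubstituted phenoxide is untested, and attack through the prenyl‑bearing carbon, through oxygen, or with loss of silicon may compete. The fallback replaces asymmetric catalysis by resolution. It sets out from 5 and 12: achiral Pd(PPh3)4 in THF gives racemic 13 F1, freed from regioisomers by chromatography. F1 is crystallised with 1‑phenylethylamine from EtOAc/heptane as the diastereomeric salt 1‑phenylethylammonium (6R)‑enolate F2 (using the amine enantiomer that makes this salt the less soluble one). The (6S)‑enantiomer F3 stays in the mother liquor. Partition of F2 between 1 M HCl and Et2O returns to the route at 13.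

**Step 6 (hydroboration/Suzuki).** The neopentyl‑type alkene may hydroborate slowly, so carbonyl reduction or a persistent O–B chelate could interfere. The fallback replaces boron by rhodium hydroformylation and olefination. It sets out from 15: Rh(acac)(CO)2/Xantphos, CO/H2 (1:1, 20 bar), toluene, 80 °C gives the linear aldehyde 2-[(1R,5R,7S)-4-hydroxy-5,8,8-trimethyl-1-(3-methylbut-2-en-1-yl)-3-(2-methylpropanoyl)-2,9-dioxobicyclo[3.3.1]non-3-en-7-yl]acetaldehyde F4 (Rh–H also adds from the exo face; 7S is the same spatial arrangement, only the CIP priorities change). Wittig reaction with isopropylidene(triphenyl)phosphorane (from isopropyltriphenylphosphonium iodide and KHMDS, 2.2 equiv, THF, −78 → 0 °C) then rejoins the route at 19.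

## Further compounds

F1 | step 4 | racemic 3,5-dihydroxy-6-methyl-2-(3-methylbut-2-en-1-yl)-6-{3-methyl-2-[(trimethylsilyl)methyl]but-2-en-1-yl}-4-(2-methylpropanoyl)cyclohexa-2,4-dien-1-one | CC(C)=C(C[Si](C)(C)C)CC1(C)C(=O)C(CC=C(C)C)=C(O)C(C(=O)C(C)C)=C1O
F2 | step 4 | 1-phenylethylammonium salt of the (6R)-enolate of 13 (configuration of the amine not encoded in the SMILES) | CC([NH3+])c1ccccc1.CC(C)=C(C[Si](C)(C)C)C[C@@]1(C)C(=O)C(CC=C(C)C)=C([O-])C(C(=O)C(C)C)=C1O
F3 | step 4 | (6S)-enantiomer of 13 (mother liquor) | CC(C)=C(C[Si](C)(C)C)C[C@]1(C)C(=O)C(CC=C(C)C)=C(O)C(C(=O)C(C)C)=C1O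
F0 | step 5 | none | none
F4 | step 6 | 2-[(1R,5R,7S)-4-hydroxy-5,8,8-trimethyl-1-(3-methylbut-2-en-1-yl)-3-(2-methylpropanoyl)-2,9-dioxobicyclo[3.3.1]non-3-en-7-yl]acetaldehyde | O=CC[C@@H]1C[C@@]2(C)C(=O)[C@](CC=C(C)C)(C(=O)C(C(=O)C(C)C)=C2O)C1(C)C
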